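The route cuts both ring C–C(=O) bonds of the furan-2,5-dione. The tetrasubstituted C3=C4 olefin carries the C16 chain on C3 and the methyl group on C4, and it is read as a former triple bond. Carbonyl carbons C2 and C5 are read as two molecules of CO2, held cis so that O1 can bridge them. A nickel-catalysed reductive double carboxylation forms C2–C3 and C4–C5 in a single operation. A nickelacycle imposes the syn geometry, and regiochemistry does not matter because either insertion order gives the same diacid. The precursor is a linear, methyl-capped C19 alkyne, (2S)-nonadec-17-yn-2-yl acetate, whose only stereocentre is purchased in (S)-butane-1,3-diol.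

Key step: step 6

Remark: once protonated, a 2,3-dialkylmaleic acid equilibrates with its anhydride during work-up, so the diacid from step 6 is handled only as a crude extract and passed straight into step 7.

Step 1
Reactants: 1 1,12-dibromododecane (3 equiv); 2 1-propynyllithium (commercial solid)
Product: 3 15-bromopentadec-2-yne
Conditions: THF/DMPU, 0 °C → rt; surplus 1 recovered by chromatography (hexanes)
Reagents that add atoms: none
Why: SN2 alkylation of a lithium acetylide by a primary bromide, accelerated by the dipolar cosolvent; the excess of the symmetrical dibromide statistically suppresses the second substitution.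

Step 2
Reactants: 4 (S)-butane-1,3-diol
Product: 5 (3S)-3-hydroxybutyl 4-methylbenzenesulfonate
Conditions: TsCl (1 equiv), Et3N, CH2Cl2, −20 → 0 °C
Reagents that add atoms: p-toluenesulfonyl chloride, Cc1ccc(cc1)S(=O)(=O)Cl
Why: Chemoselective tosylation of a diol, in which the unhindered primary hydroxyl should react much faster than the secondary one at low temperature with one equivalent of TsCl; the C3 stereocentre takes no part.

Step 3
Reactants: 5 (3S)-3-hydroxybutyl 4-methylbenzenesulfonate
Product: 6 (3S)-3-[(triethylsilyl)oxy]butyl 4-methylbenzenesulfonate
Conditions: TESCl, imidazole, CH2Cl2, 0 °C → rt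
Reagents that add atoms: chlorotriethylsilane, CC[Si](Cl)(CC)CC
Why: Imidazole-promoted silyl ether formation removes the proton that would quench the Grignard reagent and the alkoxide that could displace the tosylate to give 2-methyloxetane, and the labile triethylsilyl group can be shed in the next work-up without a step of its own.

Step 4
Reactants: 3 15-bromopentadec-2-yne; 6 (3S)-3-[(triethylsilyl)oxy]butyl 4-methylbenzenesulfonate
Product: 9 (S)-nonadec-17-yn-2-ol, via pentadec-13-ynylmagnesium bromide 7 (not isolated), via triethylsilyl ether 8 (not isolated)
Conditions: 3, Mg, THF, 45 °C; then 6, Li2CuCl4 (5 mol %), THF, −78 °C → rt; then 1 M HCl, THF, rt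
Reagents that add atoms: magnesium, [Mg] (present only in intermediate 7)
Why: Copper-catalysed alkyl–alkyl Grignard cross-coupling (SN2 displacement of a primary tosylate by a transient magnesium cuprate), to which the internal alkyne and the silyl ether are inert; the stereocentre lies two carbons from the reacting centre and is retained, and dilute acid then hydrolyses the silyl ether.

Step 5
Reactants: 9 (S)-nonadec-17-yn-2-ol
Product: 10 (2S)-nonadec-17-yn-2-yl acetate
Conditions: Ac2O, pyridine, DMAP (cat.), rt
Reagents that add atoms: acetic anhydride, CC(=O)OC(C)=O
Why: DMAP-catalysed O-acylation leaves the C–O bond at C2 intact and therefore keeps the S configuration.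

Step 6
Reactants: 10 (2S)-nonadec-17-yn-2-yl acetate; 11 carbon dioxide
Product: 13 (Z)-2-[(15S)-15-acetoxyhexadecyl]-3-methylbut-2-enedioic acid, via magnesium dicarboxylate 12 (not isolated)
Conditions: Ni(acac)2 (10 mol %), 2,2'-bipyridine (10 mol %), Zn powder (3 equiv), MgBr2 (3 equiv), 4 Å MS, DMF, CO2 (1 atm), rt; filter off Zn (Celite); then cold 1 M HCl, EtOAc
Reagents that add atoms: carbon dioxide 11, O=C=O (two molecules); MgBr2 (magnesium dibromide), [Mg+2].[Br-].[Br-] (cation present only in intermediate 12)
Why: Zinc reduces Ni(acac)2/bipyridine to zerovalent nickel, which couples the triple bond of 10 oxidatively with one CO2 to a five-membered oxanickelacyclopentenone; MgBr2 strips the carboxylate from nickel, zinc reduces the resulting alkenylnickel bromide to a monovalent alkenylnickel species, and its nucleophilic C–Ni bond inserts the second CO2, releasing 12 and returning nickel to the cycle. The closest known reaction type is this same nickel/zinc reductive double carboxylation of unactivated internal alkynes under one atmosphere of CO2, so only the molecule is new. No ring of the target is closed here: the only ring involved is the transient nickelacycle, formed by oxidative cyclometallation, and the future O1 is still part of two separate carboxyl groups in 13. No stereocentre is created; the one stereochemical element set is the Z olefin geometry, which follows from the syn placement of the new C–C bond and the C–Ni bond in the metallacycle and from retention at the alkenyl carbon during the second insertion. Regioselectivity is not needed, because first carboxylation at C17 or at C18 leads to the same product, and chemoselectivity is secured by the substrate, whose acetate is aprotic, fourteen methylene groups away from the alkyne and inert to Zn and MgBr2 in DMF at room temperature. The real demand is rigorous dryness (sieves, anhydrous MgBr2), since a proton source would intercept the alkenylnickel intermediate at the monoacid stage, and zinc is removed before acidification so that it cannot reduce the electron-poor olefin.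

Step 7
Reactants: 13 (Z)-2-[(15S)-15-acetoxyhexadecyl]-3-methylbut-2-enedioic acid (crude EtOAc extract)
Product: 14 3-[(15S)-15-acetoxyhexadecyl]-4-methylfuran-2,5-dione (target)
Conditions: MgSO4; toluene, 60 °C, evaporation (azeotropic drying); SiO2
Reagents that add atoms: none
Why: Cyclodehydration by intramolecular nucleophilic acyl substitution (5-exo-trig attack of one carboxyl oxygen on the other carboxyl carbon) is strongly favoured for cis-2,3-dialkylbutenedioic acids because the two alkyl groups press the carboxyl groups together, and these mild conditions leave the secondary acetate and its stereocentre alone.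

Compound list
1 | 1,12-dibromododecane | BrCCCCCCCCCCCCBr | starting material
2 | 1-propynyllithium | CC#C[Li] | starting material
3 | 15-bromopentadec-2-yne | CC#CCCCCCCCCCCCCBr | intermediate
4 | (S)-butane-1,3-diol | C[C@H](O)CCO | starting material
5 | (3S)-3-hydroxybutyl 4-methylbenzenesulfonate | C[C@H](O)CCOS(=O)(=O)c1ccc(C)cc1 | intermediate
6 | (3S)-3-[(triethylsilyl)oxy]butyl 4-methylbenzenesulfonate | C[C@H](O[Si](CC)(CC)CC)CCOS(=O)(=O)c1ccc(C)cc1 | intermediate
7 | pentadec-13-ynylmagnesium bromide | CC#CCCCCCCCCCCCC[Mg]Br | intermediate
8 | triethyl{[(2S)-nonadec-17-yn-2-yl]oxy}silane | C[C@H](O[Si](CC)(CC)CC)CCCCCCCCCCCCCCC#CC | intermediate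
9 | (S)-nonadec-17-yn-2-ol | C[C@H](O)CCCCCCCCCCCCCCC#CC | intermediate
10 | (2S)-nonadec-17-yn-2-yl acetate | CC(=O)O[C@@H](C)CCCCCCCCCCCCCCC#CC | intermediate
11 | carbon dioxide | O=C=O | starting material
12 | magnesium (Z)-2-[(15S)-15-acetoxyhexadecyl]-3-methylbut-2-enedioate | CC(=O)O[C@@H](C)CCCCCCCCCCCCCC/C(C(=O)[O-])=C(\C)C(=O)[O-].[Mg+2] | intermediate
13 | (Z)-2-[(15S)-15-acetoxyhexadecyl]-3-methylbut-2-enedioic acid | CC(=O)O[C@@H](C)CCCCCCCCCCCCCC/C(C(=O)O)=C(\C)C(=O)O | intermediate
14 | 3-[(15S)-15-acetoxyhexadecyl]-4-methylfuran-2,5-dione | CC(=O)O[C@@H](C)CCCCCCCCCCCCCCC1=C(C)C(=O)OC1=O | target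

Total step count: 7. Longest linear sequence: 6 steps (4 → 5 → 6 → 9 → 10 → 13 → 14); step 1 is the convergent branch.

Steps most likely to fail

Step 6. The catalytic cycle may stall after the first CO2 if adventitious protons cleave the alkenyl–nickel bond, or zerovalent nickel may divert the alkyne into oligomerisation. The fallback sets out from 10 and returns at 14, and it brings in the two C1 units in separate stoichiometric events. Ni(cod)2 and 2,2'-bipyridine (one equivalent each) in THF under CO2 should couple 10 with one CO2. This would give a pair of stable regioisomeric metallacycles, the C18-nickelated oxanickelacyclopentenone F1 and the C17-nickelated oxanickelacyclopentenone F2, which are collected together. Exposure of the mixture to CO (1 atm) should insert CO into the alkenyl–nickel bond. Reductive elimination of the acyl and carboxylate ligands would then release anhydride 14 from both isomers. Neither a reductant nor a second CO2 insertion is required.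

Step 4. Wurtz-type homocoupling during magnesium insertion, or slow displacement with competing attack of the Grignard reagent at sulfur, could erode the fragment union. The fallback sets out from 6 and 3 and returns at 8, and it replaces organometallic cross-coupling with carbanion alkylation. PhSO2Na in DMF at 60 °C should convert 6 into (S)-triethyl{[4-(phenylsulfonyl)butan-2-yl]oxy}silane F3. Deprotonation with n-BuLi in THF at −78 °C and alkylation with bromide 3 in the presence of DMPU should give (2S)-4-(phenylsulfonyl)-2-[(triethylsilyl)oxy]nonadec-17-yne F4, whose epimers at C4 are inconsequential. Reductive desulfonylation with Na(Hg) and Na2HPO4 in MeOH, which spares an unactivated internal alkyne, should deliver silyl ether 8. The dilute-acid treatment of step 4 then turns 8 into 9.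

Step 1. Over-alkylation, together with a tedious separation of three non-polar species of similar mobility, could make the monoalkylation impractical. The fallback sets out from 2 and returns at 3, and it breaks the symmetry with a polar handle. Purchased 12-bromododecan-1-ol F5 is treated with two equivalents of 2 in THF/DMPU. The first equivalent deprotonates the hydroxyl and the second displaces bromide, giving pentadec-13-yn-1-ol F6, which is easily purified by its polarity. An Appel reaction (CBr4, PPh3, CH2Cl2, 0 °C) should then give bromide 3.

Further compounds
F1 | step 6 | (2,2'-bipyridine)nickel oxanickelacyclopentenone with Ni on the methyl-bearing carbon C18 and the carboxylate carbon on C17 (ligand written as a separate component) | CC(=O)O[C@@H](C)CCCCCCCCCCCCCCC1=C(C)[Ni]OC1=O.c1ccc(nc1)-c1ccccn1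
F2 | step 6 | (2,2'-bipyridine)nickel oxanickelacyclopentenone with Ni on the chain-bearing carbon C17 and the carboxylate carbon on C18 (ligand written as a separate component) | CC(=O)O[C@@H](C)CCCCCCCCCCCCCCC1=C(C)C(=O)O[Ni]1.c1ccc(nc1)-c1ccccn1
F3 | step 4 | (S)-triethyl{[4-(phenylsulfonyl)butan-2-yl]oxy}silane | C[C@H](O[Si](CC)(CC)CC)CCS(=O)(=O)c1ccccc1
F4 | step 4 | (2S)-4-(phenylsulfonyl)-2-[(triethylsilyl)oxy]nonadec-17-yne, both C4 epimers | C[C@H](O[Si](CC)(CC)CC)CC(CCCCCCCCCCCCC#CC)S(=O)(=O)c1ccccc1
F5 | step 1 | 12-bromododecan-1-ol (purchased) | OCCCCCCCCCCCCBr
F6 | step 1 | pentadec-13-yn-1-ol | CC#CCCCCCCCCCCCCO
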